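**Plan**

1. Feature: in ring A (C1–C5, C10) the quaternary C4 carries the formyl carbon C19 and stands next to the carbinol C3. This aldol-type triad C3(O)–C4–C19HO is the retron of the 1,2-shift of a 2,3-epoxy silyl ether. The retrosynthesis therefore cuts C3–C4 and rejoins C3–C19, which puts C19 back into a seven-membered "A-homo" ring as a 3β-siloxy 4,19-β-epoxide.
2. Further cuts are C3–C19 (carbonyl-ene), C2–C3 (hydroformylation), C8=C17 (Wittig), C13=C14 (HWE), C9–C11 (Michael) and C1–C10 (copper-catalysed addition). Reconnecting C4–C7 then gives (+)-verbenone, which supplies C4–C10, C18, C19 and C20.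
3. Forward: ring B is carried inside verbenone. C10 and the C9 chain are installed on the bicycle and the cyclobutane is opened. The seven-membered ring is closed onto C5/C10 and contracted last to ring A, then the acetate goes in and the silyl groups come out.
4. Stereochemistry: C5 comes from verbenone and C10 from addition anti to the CMe2 bridge. C9 is set by equilibration next to the C8 ketone and C3 by CBS reduction. C4 is set by the relay C3–OH → syn epoxide → anti 1,2-shift, and C13=C14 (E) by HWE.

Key step: step 15

Assumption: (1R,5R)-(+)-verbenone is taken as commercial (it is also one allylic oxidation away from commercial (1R)-(+)-α-pinene). Labdane numbering (C1–C20) is used for every intermediate.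

Step 1
Reactants: 1 (1R,5R)-(+)-verbenone
Product: 2 4,6,6-trimethyl-2-(trimethylsilyloxy)-4-vinylbicyclo[3.1.1]hept-2-ene (vinyl on the face away from the CMe2 bridge)
Conditions: CH2=CHMgBr, CuBr·SMe2 (10 mol %), Me3SiCl, DMPU, THF, −78 → −20 °C; Et3N, cold aq. NaHCO3
Reagents that add atoms: vinylmagnesium bromide C=C[Mg]Br; chlorotrimethylsilane C[Si](C)(C)Cl
Why: Copper-catalysed conjugate addition of a Grignard reagent with in situ silylation, in which the vinyl group should reach C10 from the face opposite the CMe2 bridge and so set the quaternary centre (vinyl trans, CH3 cis to the C5–C4 bond), while the enol ether can only be C8=C9 because the other alpha carbon (C7) is a bridgehead.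

Step 2
Reactants: 2 silyl enol ether; 3 methyl vinyl ketone
Product: 4 4,6,6-trimethyl-3-(3-oxobutyl)-4-vinylbicyclo[3.1.1]heptan-2-one (oxobutyl and vinyl both on the face away from the bridge)
Conditions: TiCl4 (1.1 equiv), CH2Cl2, −78 °C; aq. NaHCO3
Reagents that add atoms: none
Why: Mukaiyama–Michael addition, in which C9 of the regiodefined silyl enol ether attacks the TiCl4-activated enone from the face away from the CMe2 bridge, so that C11 first stands cis to the vinyl group, a provisional configuration that is corrected in steps 4 and 5.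

Step 3
Reactants: 4 diketone
Product: 5 methyl (2E)-3-methyl-5-(4,6,6-trimethyl-2-oxo-4-vinylbicyclo[3.1.1]hept-3-yl)pent-2-enoate
Conditions: (MeO)2P(O)CH2CO2Me, NaH, THF, 0 → 50 °C
Reagents that add atoms: trimethyl phosphonoacetate COC(=O)CP(=O)(OC)OC
Why: Horner–Wadsworth–Emmons olefination, in which the stabilised anion should react only with the unhindered methyl ketone C13 (C8 is flanked by a bridgehead and by the branched C9) and should favour the E-enoate, the minor Z isomer being removed by chromatography.

Step 4
Reactants: 5 bicyclic keto ester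
Product: 7 ring-B ketone methyl (2E)-5-[3-(2-acetoxypropan-2-yl)-2-methyl-6-oxo-2-vinylcyclohexyl]-3-methylpent-2-enoate (5αH 9αH 10β-CH3), via enol acetate 6 (not isolated)
Conditions: Ac2O, BF3·OEt2 (cat.), Zn(OAc)2, 0 °C → rt; then K2CO3 (cat.), MeOH, rt
Reagents that add atoms: acetic anhydride CC(=O)OC(C)=O
Why: Lewis-acid acetolysis of an alpha-cyclobutyl ketone as known for 4,4-disubstituted nopinones, in which acylation at the C8 oxygen lets the strained C7–C4 bond ionise to the tertiary C4 cation that acetate captures before the poorly nucleophilic vinyl and enoate groups can interfere, after which carbonate-catalysed methanolysis of the enol acetate frees the ketone and equilibrates C9 towards the equatorial side chain (9αH), C5 and C10 being untouched.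

Step 5
Reactants: 7 ring-B ketone
Product: 8 8(17)-methylene ester (C4 tertiary acetate retained)
Conditions: Ph3PCH3Br, KOtBu, toluene, rt → 60 °C
Reagents that add atoms: methyltriphenylphosphonium bromide C[P+](c1ccccc1)(c1ccccc1)c1ccccc1.[Br-]
Why: Wittig methylenation, in which the basic ylide keeps the C9 epimers in equilibrium and should consume the equatorial one faster because only there is the alpha trajectory at C8 open (the beta face is screened by the axial C20 methyl), after which C9 can no longer epimerise.

Step 6
Reactants: 8 methylene ester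
Product: 9 diol (C15 primary E-allylic alcohol, C4 tertiary alcohol)
Conditions: i-Bu2AlH (5 equiv), CH2Cl2, −78 → 0 °C; aq. potassium sodium tartrate
Reagents that add atoms: none
Why: Hydride reduction of esters with i-Bu2AlH, which should give the E-allylic alcohol by 1,2-reduction of the enoate and cleave the tertiary acetate in the same operation without touching a stereocentre or an olefin.

Step 7
Reactants: 9 diol
Product: 10 15-O-TBDPS ether (C4 tertiary alcohol free)
Conditions: t-BuPh2SiCl, imidazole, CH2Cl2, 0 °C
Reagents that add atoms: tert-butylchlorodiphenylsilane CC(C)(C)[Si](Cl)(c1ccccc1)c1ccccc1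
Why: Chemoselective silylation, since the bulky chlorosilane reacts with the primary allylic alcohol only and the tertiary carbinol is inert.

Step 8
Reactants: 10 tertiary alcohol
Product: 11 tetraene with isopropenyl at C5 (C4=C19H2, C18 methyl)
Conditions: Burgess reagent, toluene, 50 °C
Reagents that add atoms: none
Why: Burgess dehydration (syn elimination of a sulfamate), in which six methyl hydrogens compete with the single hindered C5–H and a C4=C5 olefin would suffer allylic strain against quaternary C10, so that the isopropenyl group should form and C5 stay intact.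

Step 9
Reactants: 11 tetraene
Product: 12 aldehyde (C10–CH2CH2–C3HO)
Conditions: CO/H2 (1:1, 10 bar), Rh(acac)(CO)2 (1 mol %), Xantphos, toluene, 60 °C
Reagents that add atoms: carbon monoxide [C-]#[O+]
Why: Linear-selective rhodium-catalysed hydroformylation, in which only the monosubstituted vinyl group reacts at a useful rate (the 1,1-disubstituted and trisubstituted olefins are far slower) and the quaternary C10 forces the formyl group onto the terminal carbon, which adds C3.

Step 10
Reactants: 12 aldehyde
Product: 13 A-homo alcohol (seven-membered ring C1-C2-C3-C19-C4-C5-C10, 3-OH as epimer mixture, exocyclic C4=C18H2)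
Conditions: Me2AlCl (2 equiv), CH2Cl2, −78 → 0 °C; aq. HCl
Reagents that add atoms: none
Why: Lewis-acid-promoted intramolecular carbonyl-ene reaction of a 6-methylhept-6-enal unit (tether on the central ene carbon), in which C19 attacks the complexed aldehyde C3, a methyl hydrogen passes to oxygen and the seven-membered ring closes on the trans-diequatorial C5/C10 substituents, the C3 configuration being irrelevant because step 11 erases it.

Step 11
Reactants: 13 A-homo alcohol
Product: 15 A-homo enone (C3 ketone conjugated to C19=C4 bearing the C18 methyl), via exo-methylene ketone 14 (not isolated)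
Conditions: Dess–Martin periodinane, CH2Cl2, rt; aqueous work-up; DBU (10 mol %), CH2Cl2, rt
Reagents that add atoms: none
Why: Dess–Martin oxidation followed by base-catalysed conjugation of the beta,gamma-unsaturated ketone through its dienolate, which should move the exocyclic double bond into the more stable trisubstituted C19=C4 enone position without touching C5.

Step 12
Reactants: 15 A-homo enone
Product: 16 (3S)-allylic alcohol (3β-OH)
Conditions: (R)-Me-CBS oxazaborolidine (20 mol %), catecholborane, toluene, −78 °C
Reagents that add atoms: none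
Why: Corey–Bakshi–Shibata reduction, in which the alkenyl branch (C19) acts as the large and C2H2 as the small group so that the (R)-catalyst should deliver hydride to the alpha face and give the 3S (3β) alcohol, the face that the axial C20 methyl also leaves open.

Step 13
Reactants: 16 allylic alcohol
Product: 17 3β-hydroxy-4β,19β-epoxide
Conditions: VO(acac)2 (3 mol %), t-BuOOH, CH2Cl2, 0 °C
Reagents that add atoms: tert-butyl hydroperoxide CC(C)(C)OO
Why: Hydroxyl-directed epoxidation, in which the vanadium alkoxide of the 3β-OH delivers oxygen to the same face of C19=C4 (syn epoxy alcohol, as known for cyclohept-2-enols) and leaves the C8(17) olefin and the silyl-protected C13 olefin alone.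

Step 14
Reactants: 17 epoxy alcohol
Product: 18 3β-triethylsilyl ether of 17
Conditions: Et3SiCl, imidazole, CH2Cl2, 0 °C
Reagents that add atoms: chlorotriethylsilane CC[Si](Cl)(CC)CC
Why: Standard silylation of a secondary alcohol under non-acidic conditions that keep the epoxide closed, the silyl ether being the activating group for the key step.

Step 15
Reactants: 18 epoxy silyl ether
Product: 19 3β-triethylsilyloxy-15-(tert-butyldiphenylsilyloxy)labda-8(17),13E-dien-19-al
Conditions: methylaluminium bis(4-bromo-2,6-di-tert-butylphenoxide), MeAl(OAr)2 (2 equiv, made from Me3Al and 2 ArOH in CH2Cl2, rt), CH2Cl2, −78 °C; aqueous work-up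
Reagents that add atoms: none
Why: The bulky oxophilic aluminium phenoxide binds the epoxide oxygen, the C4–O bond stretches towards the tertiary C4 cation, and in concert the C3–C19 bond migrates from C19 to the opposite (alpha) side of C4 while C19 becomes the aluminium-complexed formyl carbon. The closest known reaction type is the organoaluminium-promoted rearrangement of 2,3-epoxy silyl ethers to beta-siloxy aldehydes (a semipinacol or Meinwald-type 1,2-shift), together with the contraction of 1-methylcycloalkene oxides to 1-methylcycloalkanecarbaldehydes. Ring A (C1, C2, C3, C4, C5, C10) is closed not by an exo or endo cyclisation but by this suprafacial 1,2-alkyl shift, which makes C3–C4, breaks C3–C19 and so contracts the seven-membered ring to six with C19 expelled as the axial aldehyde. C4 is formed with inversion because C3 enters anti to the departing beta oxygen, so the beta epoxide placed by the 3β-OH in step 13 gives 4α-CH3 and 4β-CHO, and C3 migrates with retention and keeps its 3β oxygen. The step needs C4–O rather than C19–O cleavage, which the tertiary nature of C4 and the inductive effect of the C3 oxygen on C19 secure, and it needs migration of C3 rather than of the C19 hydrogen, which the lone-pair-assisted migratory aptitude of the siloxy-bearing carbon and the preference of the large Lewis acid for an unhindered aldehyde complex secure. The aprotic, non-nucleophilic reagent at −78 °C should leave the C8(17) and C13 olefins and both silyl ethers untouched.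

Step 16
Reactants: 19 siloxy aldehyde
Product: 21 3β-acetoxy-15-(tert-butyldiphenylsilyloxy)labda-8(17),13E-dien-19-al, via hydroxy aldehyde 20 (not isolated)
Conditions: HF·pyridine, pyridine, THF, 0 °C; aqueous work-up; Ac2O, DMAP (cat.), pyridine, rt
Reagents that add atoms: acetic anhydride CC(=O)OC(C)=O
Why: Fluoride cleavage of the labile triethylsilyl ether beside the far more robust TBDPS ether, followed by DMAP-catalysed acetylation of the crude beta-hydroxy aldehyde, which avoids strong base and hence retro-aldol cleavage (C4 bears no hydrogen, so elimination is impossible).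

Step 17
Reactants: 21 acetoxy aldehyde
Product: 22 3β-acetoxy-15-hydroxylabda-8(17),13E-dien-19-al (target)
Conditions: HF·pyridine, THF, 0 °C → rt
Reagents that add atoms: none
Why: Fluoride cleavage of the TBDPS ether under mildly acidic conditions that should leave the acetate, the hindered aldehyde and both olefins untouched.

**Compound list**

1 | (1R,5R)-(+)-verbenone | CC1=CC(=O)[C@@H]2C[C@H]1C2(C)C | starting material
2 | 4,6,6-trimethyl-2-(trimethylsilyloxy)-4-vinylbicyclo[3.1.1]hept-2-ene, vinyl anti to the CMe2 bridge | C[C@@]1(C=C)C=C(O[Si](C)(C)C)[C@@H]2C[C@H]1C2(C)C | intermediate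
3 | methyl vinyl ketone | C=CC(C)=O | starting material
4 | 4,6,6-trimethyl-3-(3-oxobutyl)-4-vinylbicyclo[3.1.1]heptan-2-one, oxobutyl and vinyl anti to the bridge | C[C@@]1(C=C)[C@H](CCC(C)=O)C(=O)[C@@H]2C[C@H]1C2(C)C | intermediate
5 | methyl (2E)-3-methyl-5-(4,6,6-trimethyl-2-oxo-4-vinylbicyclo[3.1.1]hept-3-yl)pent-2-enoate | C[C@@]1(C=C)[C@H](CC/C(C)=C/C(=O)OC)C(=O)[C@@H]2C[C@H]1C2(C)C | intermediate
6 | ring-opened C7=C8 enol acetate with C4 tertiary acetate (C9 still axial) | CC(=O)OC1=CC[C@@H](C(C)(C)OC(C)=O)[C@](C)(C=C)[C@@H]1CC/C(C)=C/C(=O)OC | intermediate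
7 | ring-B ketone, 5αH, 9αH, 10β-CH3, 10α-vinyl, C4 tertiary acetate, E-enoate | O=C1CC[C@@H](C(C)(C)OC(C)=O)[C@](C)(C=C)[C@H]1CC/C(C)=C/C(=O)OC | intermediate
8 | 8(17)-methylene ester | C=C1CC[C@@H](C(C)(C)OC(C)=O)[C@](C)(C=C)[C@H]1CC/C(C)=C/C(=O)OC | intermediate
9 | diol (C15-OH, C4-OH) | C=C1CC[C@@H](C(C)(C)O)[C@](C)(C=C)[C@H]1CC/C(C)=C/CO | intermediate
10 | 15-O-TBDPS ether of 9 | C=C1CC[C@@H](C(C)(C)O)[C@](C)(C=C)[C@H]1CC/C(C)=C/CO[Si](c2ccccc2)(c2ccccc2)C(C)(C)C | intermediate
11 | tetraene with isopropenyl at C5 | C=C1CC[C@@H](C(C)=C)[C@](C)(C=C)[C@H]1CC/C(C)=C/CO[Si](c2ccccc2)(c2ccccc2)C(C)(C)C | intermediate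
12 | C3 aldehyde | C=C1CC[C@@H](C(C)=C)[C@](C)(CCC=O)[C@H]1CC/C(C)=C/CO[Si](c2ccccc2)(c2ccccc2)C(C)(C)C | intermediate
13 | A-homo alcohol, exocyclic C4=C18H2, C3 left undefined (both epimers are oxidised in step 11) | C=C1CC[C@H]2C(=C)CC(O)CC[C@]2(C)[C@H]1CC/C(C)=C/CO[Si](c3ccccc3)(c3ccccc3)C(C)(C)C | intermediate
14 | A-homo beta,gamma-unsaturated ketone | C=C1CC[C@H]2C(=C)CC(=O)CC[C@]2(C)[C@H]1CC/C(C)=C/CO[Si](c3ccccc3)(c3ccccc3)C(C)(C)C | intermediate
15 | A-homo conjugated enone | C=C1CC[C@H]2C(C)=CC(=O)CC[C@]2(C)[C@H]1CC/C(C)=C/CO[Si](c3ccccc3)(c3ccccc3)C(C)(C)C | intermediate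
16 | (3S)-A-homo allylic alcohol (3β-OH) | C=C1CC[C@H]2C(C)=C[C@@H](O)CC[C@]2(C)[C@H]1CC/C(C)=C/CO[Si](c3ccccc3)(c3ccccc3)C(C)(C)C | intermediate
17 | 3β-hydroxy-4β,19β-epoxide | C=C1CC[C@H]2[C@@]3(C)O[C@H]3[C@@H](O)CC[C@]2(C)[C@H]1CC/C(C)=C/CO[Si](c4ccccc4)(c4ccccc4)C(C)(C)C | intermediate
18 | 3β-triethylsilyloxy-4β,19β-epoxide | C=C1CC[C@H]2[C@@]3(C)O[C@H]3[C@@H](O[Si](CC)(CC)CC)CC[C@]2(C)[C@H]1CC/C(C)=C/CO[Si](c4ccccc4)(c4ccccc4)C(C)(C)C | intermediate
19 | 3β-triethylsilyloxy-15-TBDPS-oxylabda-8(17),13E-dien-19-al | C=C1CC[C@H]2[C@@](C)(C=O)[C@@H](O[Si](CC)(CC)CC)CC[C@]2(C)[C@H]1CC/C(C)=C/CO[Si](c3ccccc3)(c3ccccc3)C(C)(C)C | intermediate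
20 | 3β-hydroxy-15-TBDPS-oxylabda-8(17),13E-dien-19-al | C=C1CC[C@H]2[C@@](C)(C=O)[C@@H](O)CC[C@]2(C)[C@H]1CC/C(C)=C/CO[Si](c3ccccc3)(c3ccccc3)C(C)(C)C | intermediate
21 | 3β-acetoxy-15-TBDPS-oxylabda-8(17),13E-dien-19-al | C=C1CC[C@H]2[C@@](C)(C=O)[C@@H](OC(C)=O)CC[C@]2(C)[C@H]1CC/C(C)=C/CO[Si](c3ccccc3)(c3ccccc3)C(C)(C)C | intermediate
22 | 3β-acetoxy-15-hydroxylabda-8(17),13E-dien-19-al | C=C1CC[C@H]2[C@@](C)(C=O)[C@@H](OC(C)=O)CC[C@]2(C)[C@H]1CC/C(C)=C/CO | target

Total step count: 17. Longest linear sequence: 17 steps (from 1).

**Steps most likely to fail**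

**Step 15.**
- What may go wrong: a hydride may migrate (from C19, or from C5 into the C4 cation) in place of C3, or the very large Lewis acid may fail to bind the crowded beta epoxide.
- The fallback sets out from 17 and uses an acyl carbon rather than a siloxy carbon as the migrating group.
- Dess–Martin oxidation gives the alpha,beta-epoxy ketone F1.
- BF3·OEt2 in CH2Cl2 at low temperature triggers the known 1,2-acyl shift of alpha,beta-epoxy ketones. C3 moves from C19 to C4 with inversion, which gives the ring-contracted beta-keto aldehyde F2.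
- NaBH4 in MeOH at −20 °C reduces both carbonyl groups. Attack at C3 comes from the alpha face, and the product is the 3β,19-diol F3.
- TEMPO (cat.) with PhI(OAc)2 oxidises the primary alcohol selectively and comes back to the route at 20.

**Step 10.**
- What may go wrong: closure of the seven-membered ring may be slow, so that chloride capture, self-condensation of the aldehyde or proton loss towards C5 takes over.
- The fallback sets out from 12 and closes the ring at the olefin rather than at C3–C19.
- Vinylmagnesium bromide gives the dienyl carbinols F4 (both C3 epimers).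
- Ring-closing metathesis with the second-generation Grubbs catalyst (H2IMes)(PCy3)Cl2Ru=CHPh joins the vinyl carbinol to the isopropenyl group and gives the cycloheptenols F5. In this variant ring carbon C19 comes from the Grignard reagent.
- MnO2 oxidation comes back to the route at 15.

**Step 2.**
- What may go wrong: bond formation at C9 next to the new quaternary centre may be too slow, so that polymerisation of the enone or simple desilylation wins.
- The fallback sets out from 2 and reverses the roles of the Michael partners.
- Eschenmoser's salt [Me2N=CH2]I gives the Mannich base F6.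
- N-methylation with MeI and treatment with DBU give the alpha-methylene ketone F7.
- The small nucleophile 2-(trimethylsilyloxy)propene adds under TiCl4 to the unhindered exocyclic C11, which forms C11–C12 in place of C9–C11.
- Brief exposure to DBU settles C9 on the less crowded side and comes back to the route at 4. C9 is in any case reset in step 4.

**Further compounds**

F1 | step 15 | A-homo 4β,19β-epoxy-3-ketone | C=C1CC[C@H]2[C@@]3(C)O[C@H]3C(=O)CC[C@]2(C)[C@H]1CC/C(C)=C/CO[Si](c4ccccc4)(c4ccccc4)C(C)(C)C
F2 | step 15 | 3-oxo-15-TBDPS-oxylabda-8(17),13E-dien-19-al | C=C1CC[C@H]2[C@@](C)(C=O)C(=O)CC[C@]2(C)[C@H]1CC/C(C)=C/CO[Si](c3ccccc3)(c3ccccc3)C(C)(C)C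
F3 | step 15 | 15-TBDPS-oxylabda-8(17),13E-diene-3β,19-diol | C=C1CC[C@H]2[C@@](C)(CO)[C@@H](O)CC[C@]2(C)[C@H]1CC/C(C)=C/CO[Si](c3ccccc3)(c3ccccc3)C(C)(C)C
F4 | step 10 | dienyl carbinols from 12 and vinylmagnesium bromide (C3 epimers) | C=C1CC[C@@H](C(C)=C)[C@](C)(CCC(O)C=C)[C@H]1CC/C(C)=C/CO[Si](c2ccccc2)(c2ccccc2)C(C)(C)C
F5 | step 10 | A-homo cycloheptenols (C3 epimers) | C=C1CC[C@H]2C(C)=CC(O)CC[C@]2(C)[C@H]1CC/C(C)=C/CO[Si](c3ccccc3)(c3ccccc3)C(C)(C)C
F6 | step 2 | 3-(dimethylaminomethyl)-4,6,6-trimethyl-4-vinylbicyclo[3.1.1]heptan-2-one | C[C@@]1(C=C)[C@H](CN(C)C)C(=O)[C@@H]2C[C@H]1C2(C)C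
F7 | step 2 | 4,6,6-trimethyl-3-methylene-4-vinylbicyclo[3.1.1]heptan-2-one | C[C@@]1(C=C)C(=C)C(=O)[C@@H]2C[C@H]1C2(C)C
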